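## The problem

3,3′-Digalloylprocyanidin B2 (21) consists of two (−)-epicatechin 3-O-gallate units joined by one C–C bond from C4 of the upper unit (rings A, B, C) to C8′ of the lower unit (rings D, E, F). Locants C2′–C8a′ denote the lower unit; in names such as 5,7,3′,4′-tetra-O-benzyl the primes keep their usual flavan meaning. There are five stereocentres: C2, C3 and C4 above and C2′ and C3′ below, all R, with both pyran rings 2,3-cis and the C4 aryl group trans to the C3 oxygen (4β). The upper three belong together: C2 and C3 exist in (−)-epicatechin, and the C3 substituent sends a nucleophile to the opposite face of a C4 cation, so C4 follows from C3. The lower pair lies beyond the flat ring D and cannot be controlled by the upper unit; C2′ has to come from an enantiopure fragment, and C3′ can then be set from C2′. The C4–C8′ bond is doubly benzylic between two phloroglucinol-type rings and breaks under strong acid; the electron-rich rings oxidise easily; C2 and C2′ epimerise under base; and the gallate esters tolerate neither hydride nor carbonyl-olefination reagents. The esters therefore enter late, and all fourteen phenols are carried as benzyl ethers and freed last by neutral hydrogenolysis. The enabling feature is the C3′–C4′ bond of ring F: C3′ bears oxygen and C4′ is a benzylic methylene on C4a′, so the bond can be formed as the C=C of a 3-methoxy-2H-chromene (the methyl enol ether of a flavan-3-one) by metathesis of a vinyl group on C4a′ with a 1-methoxyvinyl group on C2′, the two held ortho by the C8a′–O1′ ether.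

## Retrosynthesis

**Esters and benzyl ethers.** The two galloyl C–O bonds and fourteen O-benzyl bonds are cut first: 21 comes from the perbenzylated diester 20, and 20 from diol 18 and acid 19. Acylating both secondary alcohols in one operation is shorter than carrying one gallate through the route, which the methylenation and hydride steps would not allow. The forward reactions need only a forcing acylation of two axial alcohols and a clean hydrogenolysis.

**Oxidation level at C3′.** Diol 18 is traced to the silyl ether 17, this to the flavan-3-one 16, and 16 to the cyclic enol ether 15. Going through the ketone is preferred to direct functionalisation of a C3′=C4′ alkene, because a bulky hydride on a 2-aryl-chroman-3-one is the established way to the 2,3-cis alcohol. The forward steps must hydrolyse the enol ether without enolising toward C2′ and deliver hydride cis-selectively.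

**C3′=C4′ (key cut).** Ring F of 15 is opened at the enol ether double bond to give diene 14, which has a vinyl group on C4a′ and a 2-methoxyallyl ether on O1′. The neighbouring cuts are O1′–C2′ (an SN2 ring closure at a hindered benzylic carbon) and C4′–C4a′ (an acid-mediated Friedel–Crafts closure). Both would have to run in the presence of the acid-labile interflavan bond or would endanger C2′; metathesis is neutral and forms no stereocentre. The precursor has one ring fewer and two terminal alkenes of very different character, which is what an ordered ring closure needs.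

**Enol ether and O1′–C2′.** Diene 14 comes from ester 13 by methylenation of the ester carbonyl. Ester 13 is cut at O1′–C2′ into phenol 8 and the (S)-mandelate 12. An α-hydroxy ester is chosen as the C2′ electrophile because the carbonyl group disfavours ionisation, so displacement proceeds with clean inversion. The forward etherification must cope with a doubly ortho-substituted phenol.

**The C2′ fragment.** Mandelate 12 derives from keto ester 11 by catalytic enantioselective reduction, and 11 from aryl bromide 9 through aryllithium 10 by a two-carbon acylation. This gives the only stereocentre not taken from epicatechin in two steps.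

**Vinyl group on ring D.** Phenol 8 comes from salicylaldehyde 7 by methylenation, and 7 from phenol 6 by formylation ortho to the hydroxyl. A chelation-directed formylation is preferred to halogenation and cross-coupling, which would not distinguish the ortho carbon from the more activated carbon between the two benzyloxy groups.

**C4–C8′.** Phenol 6 is cut at the interflavan bond into the C4 ether 4 (a latent C4 cation) and phenol 5. This is the bond-forming mode of all procyanidin couplings and sets C4 trans to the C3 substituent. The forward reaction must also direct the cation to a carbon ortho to the free hydroxyl of 5.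

**Upper unit.** Ether 4 comes from 3 by silylation, 3 from tetrabenzyl ether 2 by benzylic oxidation at C4, and 2 from (−)-epicatechin (1). Three of the five stereocentres are thus bought or follow from bought ones.

## Roads not taken

**Alternative 1:** Ring A of the upper unit is built last: C4a–C8a and C5–C6 are formed when the siloxyalkyne A2, which already carries C4, the complete lower unit and an (E)-styryl arm, is heated with 3-benzyloxycyclobut-2-enone A3. The Danheiser benzannulation (vinylketene formation, [2+2] with the ynol ether, 4π opening, 6π closure, tautomerisation) would give phenol A1 with the future O1 free.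
- Merits: the substitution pattern of ring A is fixed by mechanism, and the C4–C8′ bond is present from the start, so no Friedel–Crafts regiochemistry arises. The lower unit can be a natural epicatechin derivative with C2′ and C3′ intact. In these two respects this road is better than the chosen one, which must answer a regiochemical question in step 4 and build ring F with both lower stereocentres.
- Weak points: C4 in A2 is at once propargylic, allylic and benzylic. It has to be created enantioselectively with no good handle and kept through a thermal reaction at about 80–110 °C, where its acidic C–H can epimerise or isomerise to an allene. After A1, ring C is still open: an (E)-alkene leads naturally to a 2,3-trans ring, so the cis alcohol needs an additional oxidation–reduction, plus silyl group exchange.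
- Comparison: the chosen plan takes C2, C3 and C4 from epicatechin by one trans-selective bond formation. Against the intact lower unit of A1 it sets C2′ by a catalytic reduction and C3′ by a precedented hydride reduction, and it never carries a labile C4 stereocentre through ketene chemistry.

**Alternative 2:** The same ring F is closed at C4′–C4a′. In the epoxide A5 the ring D oxygen bears a (3,4-dibenzyloxyphenyl)(oxiranyl)methyl group; BF3·OEt2 would activate the terminal epoxide, and C4a′ would attack the CH2 terminus in a 6-endo Friedel–Crafts alkylation, giving A4 with the C3′ hydroxyl unveiled and the upper gallate already in place.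
- Merits: C3′ appears directly at the alcohol level with its configuration fixed beforehand. No vinyl group, ketone or hydride step is needed, and the upper ester can be installed early. From the C4 adduct onward this road would be about four steps shorter than the chosen plan, and in step economy it is the better one.
- Weak points: the Lewis acid must activate the epoxide next to a benzylic aryl ether at C2′ whose 3,4-dialkoxyphenyl group invites ionisation, which would erase C2′ or fragment the molecule; the interflavan bond is exposed to the same acid. The 6-endo attack at the primary carbon competes with 5-exo attack at C3′ and with hydride shift of the activated epoxide to an aldehyde. Making A5 needs the same hindered aryl ether formation as the chosen plan, but at a benzylic carbon flanked by an epoxide, with no carbonyl to suppress SN1 scrambling.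
- Comparison: the chosen plan pays for its extra steps and its passage through an epimerisable ketone with a ring closure under neutral conditions and with a C2′ centre that is flanked by an ester or enol ether whenever it is under stress.

**Alternative 3:** Ring C is made in one cycloaddition. The ring A benzhydrol A7 would release the ortho-quinone methide A8, which adds the (Z)-styrylsilane A9 in a [4+2] reaction, forming O1–C2 and C3–C4 and giving the 3-silylflavan A6. A Tamao–Fleming oxidation would then turn the C3–Si bond of A6 into C3–O with retention.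
- Merits: two bonds and three stereocentres arise in one step, the route is highly convergent, and the lower unit is again an intact epicatechin derivative. The (Z)-alkene geometry translates into the 2,3-cis relationship. In convergency this road is superior to the chosen one.
- Weak points: the only stereocentres in A8 sit on ring F, far from the reacting heterodiene, so the two faces are hardly differentiated and the (2R,3R,4R) and (2S,3S,4S) upper units would form in comparable amounts. The 3,4-trans relationship depends on methide geometry and endo/exo orientation, neither of which is secured. A8 is a strongly donor-stabilised, weakly electrophilic quinone methide, A9 is a hindered 1,2-disubstituted alkene, and acid-induced Z-to-E isomerisation of A9 would give the 2,3-trans series.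
- Comparison: the chosen plan is linear and longer, but every stereocentre rests on a defined control element (chiral pool, substrate-directed trans attack, stereospecific inversion, bulky hydride), which A6 cannot offer for the configuration of the upper unit relative to the lower one.

Key step: step 11

Assumption: 3,5-bis(benzyloxy)phenol (5), 4-bromo-1,2-bis(benzyloxy)benzene (9) and 3,4,5-tris(benzyloxy)benzoic acid (19) are taken as purchasable benzyl-protected forms of phloroglucinol, catechol and gallic acid; the SMILES strings are binding for configuration.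

## Route

Step 1
Reactants: 1 (−)-epicatechin
Product: 2 5,7,3′,4′-tetra-O-benzyl-(−)-epicatechin
Conditions: BnBr (4.4 equiv), K2CO3, DMF, 0 °C → rt, argon
Reagents that add atoms: benzyl bromide, BrCc1ccccc1
Why: Williamson etherification; K2CO3 deprotonates only the four phenols and leaves the secondary C3 alcohol free. Low temperature and exclusion of air limit base-induced C2 epimerisation and C-benzylation of ring A.

Step 2
Reactants: 2 5,7,3′,4′-tetra-O-benzyl-(−)-epicatechin
Product: 3 4β-(2-ethoxyethoxy)-5,7,3′,4′-tetra-O-benzylepicatechin (3,4-trans)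
Conditions: DDQ (2 equiv), 2-ethoxyethanol, CH2Cl2, rt
Reagents that add atoms: 2-ethoxyethanol, CCOCCO
Why: Benzylic oxidation by hydride abstraction; DDQ removes the C4 hydride, which is activated by the three oxygens of ring A, and the alcohol traps the cation trans to the C3 hydroxyl. The resulting C4 ether is a stable, storable source of the C4 cation.

Step 3
Reactants: 3 4β-(2-ethoxyethoxy)-5,7,3′,4′-tetra-O-benzylepicatechin
Product: 4 3-O-(tert-butyldimethylsilyl)-4β-(2-ethoxyethoxy)-5,7,3′,4′-tetra-O-benzylepicatechin
Conditions: TBSCl, imidazole, DMF, rt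
Reagents that add atoms: tert-butyldimethylsilyl chloride, CC(C)(C)[Si](C)(C)Cl
Why: Silylation of the only free hydroxyl; the TBS ether keeps the upper alcohol out of the later Mitsunobu reaction and reinforces trans attack at C4. It is stable to the titanium, ruthenium and hydride reagents that follow.

Step 4
Reactants: 4 3-O-TBS-4β-(2-ethoxyethoxy)-5,7,3′,4′-tetra-O-benzylepicatechin; 5 3,5-bis(benzyloxy)phenol
Product: 6 4β-[2,4-bis(benzyloxy)-6-hydroxyphenyl]-3-O-TBS-5,7,3′,4′-tetra-O-benzylepicatechin (2,3-cis-3,4-trans)
Conditions: 5 (3 equiv), Me3SiOTf (0.3 equiv), CH2Cl2, −78 → −30 °C; Et3N quench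
Reagents that add atoms: none
Why: Friedel–Crafts alkylation through the flavan-4-yl cation, the reaction type of procyanidin interflavan couplings; the nucleophile enters anti to the 3-silyloxy group and the C2 aryl group, giving the 4β adduct. Attack ortho to the free hydroxyl is expected because two such carbons are available, each flanked by the small OH and not by two benzyloxy groups, and any O-alkylated material re-ionises and returns to the C-adduct; excess 5 suppresses double alkylation.

Step 5
Reactants: 6 4β-[2,4-bis(benzyloxy)-6-hydroxyphenyl]-3-O-TBS-5,7,3′,4′-tetra-O-benzylepicatechin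
Product: 7 4β-[2,4-bis(benzyloxy)-5-formyl-6-hydroxyphenyl]-3-O-TBS-5,7,3′,4′-tetra-O-benzylepicatechin
Conditions: MgCl2, Et3N, (CH2O)n, THF, reflux
Reagents that add atoms: formaldehyde (as paraformaldehyde), C=O
Why: Magnesium-mediated ortho-formylation of a phenol (Casnati–Skattebøl); the magnesium phenoxide delivers formaldehyde through a chelate to the single free ortho carbon, and a second formaldehyde oxidises the benzylic alkoxide to the aldehyde. The carbon between the two benzyloxy groups is not reached and the medium is non-acidic, so the interflavan bond is safe.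

Step 6
Reactants: 7 4β-[2,4-bis(benzyloxy)-5-formyl-6-hydroxyphenyl]-3-O-TBS-5,7,3′,4′-tetra-O-benzylepicatechin
Product: 8 4β-[2,4-bis(benzyloxy)-6-hydroxy-5-vinylphenyl]-3-O-TBS-5,7,3′,4′-tetra-O-benzylepicatechin
Conditions: Ph3PCH3Br (3 equiv), KOt-Bu (3 equiv), THF, 0 °C → rt; neutral work-up, used at once
Reagents that add atoms: methyltriphenylphosphonium bromide, C[P+](c1ccccc1)(c1ccccc1)c1ccccc1.[Br-]
Why: Wittig methylenation of a salicylaldehyde; the first equivalent of ylide forms the phenoxide and the excess converts the aldehyde to the vinyl group, the usual way to 2-vinylphenols. No stereocentre is touched.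

Step 7
Reactants: 9 4-bromo-1,2-bis(benzyloxy)benzene
Product: 11 methyl 2-[3,4-bis(benzyloxy)phenyl]-2-oxoacetate, via 3,4-bis(benzyloxy)phenyllithium 10 (not isolated)
Conditions: n-BuLi, THF, −78 °C; cannulated into (CO2Me)2 (2 equiv), THF, −78 °C; 1 M HCl
Reagents that add atoms: dimethyl oxalate, COC(=O)C(=O)OC
Why: Bromine–lithium exchange followed by acylation with an oxalate diester; the tetrahedral adduct persists at −78 °C, so inverse addition to excess oxalate stops at the keto ester.

Step 8
Reactants: 11 methyl 2-[3,4-bis(benzyloxy)phenyl]-2-oxoacetate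
Product: 12 methyl (S)-2-[3,4-bis(benzyloxy)phenyl]-2-hydroxyacetate
Conditions: RuCl[(R,R)-TsDPEN](p-cymene) (1 mol%), HCO2H/Et3N (5:2), DMF, rt
Reagents that add atoms: none
Why: Noyori asymmetric transfer hydrogenation of an aryl α-keto ester; the divalent ruthenium hydride and the ligand N–H deliver hydrogen to one carbonyl face in a six-membered transition state, with the aryl group held against the η6-arene. By the aryl ketone model the (R,R) ligand gives the (S)-mandelate, and recrystallisation can raise the enantiopurity.

Step 9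
Reactants: 8 4β-[2,4-bis(benzyloxy)-6-hydroxy-5-vinylphenyl]-3-O-TBS-5,7,3′,4′-tetra-O-benzylepicatechin; 12 methyl (S)-2-[3,4-bis(benzyloxy)phenyl]-2-hydroxyacetate
Product: 13 methyl (R)-2-[3,4-bis(benzyloxy)phenyl]-2-aryloxyacetate, the aryl group being ring D of 8 bonded through its phenolic oxygen
Conditions: 12 (1.5 equiv), PPh3, DIAD, toluene, 0 °C → rt
Reagents that add atoms: none
Why: Mitsunobu etherification; the phenoxide displaces the oxyphosphonium group of the α-hydroxy ester by SN2 with inversion, which sets C2′ as R. The adjacent ester carbonyl disfavours ionisation of the benzylic carbon, and the silylated upper alcohol cannot compete as the alcohol component.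

Step 10
Reactants: 13 methyl (R)-2-[3,4-bis(benzyloxy)phenyl]-2-aryloxyacetate
Product: 14 4β-{2,4-bis(benzyloxy)-6-[(R)-1-(3,4-bis(benzyloxy)phenyl)-2-methoxyallyloxy]-5-vinylphenyl}-3-O-TBS-5,7,3′,4′-tetra-O-benzylepicatechin
Conditions: Cp2Ti(μ-Cl)(μ-CH2)AlMe2 (2 equiv), pyridine (cat.), THF/toluene, −40 → 0 °C; aqueous NaOH
Reagents that add atoms: Tebbe reagent Cp2Ti(μ-Cl)(μ-CH2)AlMe2, C=[Ti](C1C=CC=C1)C1C=CC=C1.C[Al](C)Cl
Why: Tebbe methylenation of an ester to a methyl enol ether through a titanium methylidene [2+2] addition and cycloreversion. The reagent is non-basic, so the α-stereocentre C2′ is not enolised, and at or below 0 °C the styrenic alkene is left alone.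

Step 11
Reactants: 14 4β-{2,4-bis(benzyloxy)-6-[(R)-1-(3,4-bis(benzyloxy)phenyl)-2-methoxyallyloxy]-5-vinylphenyl}-3-O-TBS-5,7,3′,4′-tetra-O-benzylepicatechin
Product: 15 3-O-TBS-5,7,3′,4′-tetra-O-benzylepicatechin bonded at C4β to C8 of (2R)-5,7-bis(benzyloxy)-2-[3,4-bis(benzyloxy)phenyl]-3-methoxy-2H-chromene
Conditions: second-generation Grubbs catalyst RuCl2(=CHPh)(PCy3)(H2IMes) (10 mol%), 1,4-benzoquinone (20 mol%), degassed toluene (0.005 M), 60–70 °C, argon sparge, dark
Reagents that add atoms: none
Why: This is a ring-closing metathesis of an enol ether with an olefin. The ruthenium benzylidene first exchanges with the monosubstituted vinyl group on C4a′, then forms a ruthenacyclobutane with the CH2=C(OMe) unit with ruthenium on the CH2 carbon; cycloreversion gives the C3′=C4′ bond and Ru=CH2, and loss of ethylene makes the closure irreversible. The closest known reaction type is the formation of cyclic enol ethers from olefinic enol ethers obtained by ester methylenation, together with 2H-chromene formation from 2-vinylphenyl allyl ethers. Ring F closes as a six-membered oxacycle by joining the two terminal alkene carbons; the ortho-disposed C4a′–C8a′–O1′–C2′ unit already holds four of the six ring atoms in place. No stereocentre is formed, and C2′ is a spectator because the medium is neutral and no carbonyl group is present. The step needs cyclisation over cross-metathesis, which high dilution and the ortho geometry secure, and metathesis over ruthenium-hydride migration of the 2-methoxyallyl double bond, which would erase C2′ and is countered by 1,4-benzoquinone, degassed solvent and the lowest workable temperature. Light is excluded and the temperature kept at or below 70 °C so that the 2-aryl-2H-chromene does not open electrocyclically to a quinone methide, the one thermal path that could racemise C2′. The silyl and benzyl ethers are inert to the catalyst.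

Step 12
Reactants: 15 3-methoxy-2H-chromene dimer
Product: 16 3-O-TBS-5,7,3′,4′-tetra-O-benzylepicatechin bonded at C4β to C8 of (2R)-5,7-bis(benzyloxy)-2-[3,4-bis(benzyloxy)phenyl]chroman-3-one
Conditions: oxalic acid (aqueous), THF, 0 °C → rt; used crude
Reagents that add atoms: water, O
Why: Acid hydrolysis of an enol ether; protonation at C4′, the β-carbon, gives the C3′ oxocarbenium ion, water adds and methanol leaves. The weak acid and short contact time spare the TBS ether and the C4–C8′ bond and limit enolisation toward C2′.

Step 13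
Reactants: 16 flavan-3-one dimer
Product: 17 5,7,3′,4′-tetra-O-benzyl-3-O-TBS-epicatechin-(4β→8)-5,7,3′,4′-tetra-O-benzylepicatechin
Conditions: LiBH(s-Bu)3, LiBr, THF, −78 °C; then H2O
Reagents that add atoms: none
Why: Diastereoselective ketone reduction; the bulky hydride attacks the half-chair, which has the C2′ aryl group pseudo-equatorial, from the equatorial side. This gives the axial (3′R) alcohol cis to the aryl group, the known outcome for benzyl-protected flavan-3-ones, and the low temperature disfavours enolisation.

Step 14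
Reactants: 17 mono-TBS ether of octa-O-benzylprocyanidin B2
Product: 18 5,7,3′,4′-tetra-O-benzylepicatechin-(4β→8)-5,7,3′,4′-tetra-O-benzylepicatechin (octa-O-benzylprocyanidin B2)
Conditions: HF·pyridine, pyridine, THF, 0 °C → rt
Reagents that add atoms: none
Why: Fluoride-driven desilylation; the pyridine buffer keeps the medium too weakly acidic to cleave the interflavan bond.

Step 15
Reactants: 18 octa-O-benzylprocyanidin B2; 19 3,4,5-tris(benzyloxy)benzoic acid
Product: 20 octa-O-benzylprocyanidin B2 3,3′-bis[3,4,5-tris(benzyloxy)benzoate]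
Conditions: 19 (3 equiv), DCC, DMAP, CH2Cl2, rt
Reagents that add atoms: none
Why: Steglich esterification; the acylpyridinium ion formed from the O-acylisourea acylates both hindered axial alcohols. The C3–O and C3′–O bonds are not broken, so both configurations are retained.

Step 16
Reactants: 20 perbenzylated digallate
Product: 21 3,3′-digalloylprocyanidin B2
Conditions: H2 (1 atm), Pd(OH)2/C, THF/MeOH/H2O, rt; filtration and lyophilisation under argon
Reagents that add atoms: none
Why: Hydrogenolysis of the fourteen benzyl ethers at neutral pH; the two aryl esters, the interflavan bond and all five stereocentres are inert under these conditions.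

## Compound list

1 | (−)-epicatechin | O[C@@H]1Cc2c(O)cc(O)cc2O[C@@H]1c1ccc(O)c(O)c1 | starting material
2 | 5,7,3′,4′-tetra-O-benzyl-(−)-epicatechin | O[C@@H]1Cc2c(OCc3ccccc3)cc(OCc3ccccc3)cc2O[C@@H]1c1ccc(OCc2ccccc2)c(OCc2ccccc2)c1 | intermediate
3 | 4β-(2-ethoxyethoxy)-5,7,3′,4′-tetra-O-benzylepicatechin | O[C@@H]1[C@@H](OCCOCC)c2c(OCc3ccccc3)cc(OCc3ccccc3)cc2O[C@@H]1c1ccc(OCc2ccccc2)c(OCc2ccccc2)c1 | intermediate
4 | 3-O-TBS-4β-(2-ethoxyethoxy)-5,7,3′,4′-tetra-O-benzylepicatechin | CC(C)(C)[Si](C)(C)O[C@@H]1[C@@H](OCCOCC)c2c(OCc3ccccc3)cc(OCc3ccccc3)cc2O[C@@H]1c1ccc(OCc2ccccc2)c(OCc2ccccc2)c1 | intermediate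
5 | 3,5-bis(benzyloxy)phenol | Oc1cc(OCc2ccccc2)cc(OCc2ccccc2)c1 | starting material
6 | 4β-[2,4-bis(benzyloxy)-6-hydroxyphenyl]-3-O-TBS-5,7,3′,4′-tetra-O-benzylepicatechin | CC(C)(C)[Si](C)(C)O[C@@H]1[C@@H](c2c(OCc4ccccc4)cc(OCc4ccccc4)cc2O)c2c(OCc3ccccc3)cc(OCc3ccccc3)cc2O[C@@H]1c1ccc(OCc2ccccc2)c(OCc2ccccc2)c1 | intermediate
7 | 4β-[2,4-bis(benzyloxy)-5-formyl-6-hydroxyphenyl]-3-O-TBS-5,7,3′,4′-tetra-O-benzylepicatechin | CC(C)(C)[Si](C)(C)O[C@@H]1[C@@H](c2c(OCc4ccccc4)cc(OCc4ccccc4)c(C=O)c2O)c2c(OCc3ccccc3)cc(OCc3ccccc3)cc2O[C@@H]1c1ccc(OCc2ccccc2)c(OCc2ccccc2)c1 | intermediate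
8 | 4β-[2,4-bis(benzyloxy)-6-hydroxy-5-vinylphenyl]-3-O-TBS-5,7,3′,4′-tetra-O-benzylepicatechin | CC(C)(C)[Si](C)(C)O[C@@H]1[C@@H](c2c(OCc4ccccc4)cc(OCc4ccccc4)c(C=C)c2O)c2c(OCc3ccccc3)cc(OCc3ccccc3)cc2O[C@@H]1c1ccc(OCc2ccccc2)c(OCc2ccccc2)c1 | intermediate
9 | 4-bromo-1,2-bis(benzyloxy)benzene | Brc1ccc(OCc2ccccc2)c(OCc2ccccc2)c1 | starting material
10 | 3,4-bis(benzyloxy)phenyllithium | [Li]c1ccc(OCc2ccccc2)c(OCc2ccccc2)c1 | intermediate (not isolated)
11 | methyl 2-[3,4-bis(benzyloxy)phenyl]-2-oxoacetate | COC(=O)C(=O)c1ccc(OCc2ccccc2)c(OCc2ccccc2)c1 | intermediate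
12 | methyl (S)-2-[3,4-bis(benzyloxy)phenyl]-2-hydroxyacetate | COC(=O)[C@@H](O)c1ccc(OCc2ccccc2)c(OCc2ccccc2)c1 | intermediate
13 | methyl (R)-2-[3,4-bis(benzyloxy)phenyl]-2-aryloxyacetate (aryl = ring D of 8, bonded through its phenolic oxygen) | CC(C)(C)[Si](C)(C)O[C@@H]1[C@@H](c2c(OCc4ccccc4)cc(OCc4ccccc4)c(C=C)c2O[C@H](c4ccc(OCc5ccccc5)c(OCc5ccccc5)c4)C(=O)OC)c2c(OCc3ccccc3)cc(OCc3ccccc3)cc2O[C@@H]1c1ccc(OCc2ccccc2)c(OCc2ccccc2)c1 | intermediate
14 | 4β-{2,4-bis(benzyloxy)-6-[(R)-1-(3,4-bis(benzyloxy)phenyl)-2-methoxyallyloxy]-5-vinylphenyl}-3-O-TBS-5,7,3′,4′-tetra-O-benzylepicatechin | CC(C)(C)[Si](C)(C)O[C@@H]1[C@@H](c2c(OCc4ccccc4)cc(OCc4ccccc4)c(C=C)c2O[C@H](c4ccc(OCc5ccccc5)c(OCc5ccccc5)c4)C(OC)=C)c2c(OCc3ccccc3)cc(OCc3ccccc3)cc2O[C@@H]1c1ccc(OCc2ccccc2)c(OCc2ccccc2)c1 | intermediate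
15 | 3-O-TBS-5,7,3′,4′-tetra-O-benzylepicatechin bonded at C4β to C8 of (2R)-5,7-bis(benzyloxy)-2-[3,4-bis(benzyloxy)phenyl]-3-methoxy-2H-chromene | CC(C)(C)[Si](C)(C)O[C@@H]1[C@@H](c2c(OCc4ccccc4)cc(OCc4ccccc4)c3c2O[C@H](c4ccc(OCc5ccccc5)c(OCc5ccccc5)c4)C(OC)=C3)c2c(OCc3ccccc3)cc(OCc3ccccc3)cc2O[C@@H]1c1ccc(OCc2ccccc2)c(OCc2ccccc2)c1 | intermediate
16 | 3-O-TBS-5,7,3′,4′-tetra-O-benzylepicatechin bonded at C4β to C8 of (2R)-5,7-bis(benzyloxy)-2-[3,4-bis(benzyloxy)phenyl]chroman-3-one | CC(C)(C)[Si](C)(C)O[C@@H]1[C@@H](c2c(OCc4ccccc4)cc(OCc4ccccc4)c3c2O[C@H](c4ccc(OCc5ccccc5)c(OCc5ccccc5)c4)C(=O)C3)c2c(OCc3ccccc3)cc(OCc3ccccc3)cc2O[C@@H]1c1ccc(OCc2ccccc2)c(OCc2ccccc2)c1 | intermediate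
17 | 5,7,3′,4′-tetra-O-benzyl-3-O-TBS-epicatechin-(4β→8)-5,7,3′,4′-tetra-O-benzylepicatechin | CC(C)(C)[Si](C)(C)O[C@@H]1[C@@H](c2c(OCc4ccccc4)cc(OCc4ccccc4)c3c2O[C@H](c4ccc(OCc5ccccc5)c(OCc5ccccc5)c4)[C@H](O)C3)c2c(OCc3ccccc3)cc(OCc3ccccc3)cc2O[C@@H]1c1ccc(OCc2ccccc2)c(OCc2ccccc2)c1 | intermediate
18 | 5,7,3′,4′-tetra-O-benzylepicatechin-(4β→8)-5,7,3′,4′-tetra-O-benzylepicatechin (octa-O-benzylprocyanidin B2) | O[C@@H]1[C@@H](c2c(OCc4ccccc4)cc(OCc4ccccc4)c3c2O[C@H](c4ccc(OCc5ccccc5)c(OCc5ccccc5)c4)[C@H](O)C3)c2c(OCc3ccccc3)cc(OCc3ccccc3)cc2O[C@@H]1c1ccc(OCc2ccccc2)c(OCc2ccccc2)c1 | intermediate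
19 | 3,4,5-tris(benzyloxy)benzoic acid | OC(=O)c1cc(OCc2ccccc2)c(OCc2ccccc2)c(OCc2ccccc2)c1 | starting material
20 | octa-O-benzylprocyanidin B2 3,3′-bis[3,4,5-tris(benzyloxy)benzoate] | O=C(O[C@@H]1[C@@H](c2c(OCc4ccccc4)cc(OCc4ccccc4)c3c2O[C@H](c4ccc(OCc5ccccc5)c(OCc5ccccc5)c4)[C@H](OC(=O)c4cc(OCc5ccccc5)c(OCc5ccccc5)c(OCc5ccccc5)c4)C3)c2c(OCc3ccccc3)cc(OCc3ccccc3)cc2O[C@@H]1c1ccc(OCc2ccccc2)c(OCc2ccccc2)c1)c1cc(OCc2ccccc2)c(OCc2ccccc2)c(OCc2ccccc2)c1 | intermediate
21 | 3,3′-digalloylprocyanidin B2 | O=C(O[C@@H]1[C@@H](c2c(O)cc(O)c3c2O[C@H](c2ccc(O)c(O)c2)[C@H](OC(=O)c2cc(O)c(O)c(O)c2)C3)c2c(O)cc(O)cc2O[C@@H]1c1ccc(O)c(O)c1)c1cc(O)c(O)c(O)c1 | target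

## Step count and least certain steps

Total: 16 steps. Longest linear sequence: 14 steps from (−)-epicatechin (steps 1–6 and 9–16); the mandelate branch (steps 7 and 8) joins at step 9.

**Step 11 (key step).** The most likely failure is slow turnover. The styrenyl ruthenium alkylidene can rest as a chelate with an ortho ether oxygen, and the hindered, electron-rich 1,1-disubstituted enol ether engages slowly. Prolonged heating then allows ruthenium-hydride migration of the 2-methoxyallyl double bond, with loss of C2′, or electrocyclic opening of the product. Fallback: the ring is closed from ester 13 without passing through 14, by a titanium-alkylidene olefinic ester cyclisation. The low-valent titanium ethylidene reagent from TiCl4, Zn, PbCl2 (catalytic), TMEDA and CH3CHBr2 in THF/CH2Cl2 exchanges with the vinyl group, releasing propene, and the resulting titanium alkylidene at C4′ olefinates the ester carbonyl intramolecularly. The route is rejoined at 15; no ruthenium hydride can arise.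

**Step 4.** The cation may alkylate 5 at the carbon para to the hydroxyl (between the two benzyloxy groups) or at oxygen, or the adduct may be alkylated a second time; the regioisomer is useless for ring F. Fallback: starting from 4, the symmetrical nucleophile phloroglucinol is used with BF3·OEt2 in THF/CH2Cl2, which leaves no regiochemical choice and gives the 4β-(2,4,6-trihydroxyphenyl) adduct F1. Magnesium-mediated formylation at either of its two equivalent ring carbons gives the 4β-(3-formyl-2,4,6-trihydroxyphenyl) compound F2. Two equivalents of BnBr with K2CO3 in DMF then etherify the hydroxyl para to the formyl group and the unhindered ortho hydroxyl. The remaining hydroxyl, hydrogen-bonded to the carbonyl and flanked by the flavanyl group, stays free, and the route is rejoined at 7.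

**Step 9.** The phenol of 8 is flanked by the flavanyl and vinyl groups and may attack the oxyphosphonium ion too slowly. The activated mandelate is then diverted to alkylation of the reduced azodicarboxylate, or loses configuration through an ion pair. Fallback: starting from 12, MsCl and Et3N give methyl (S)-2-[3,4-bis(benzyloxy)phenyl]-2-(methylsulfonyloxy)acetate F3. The caesium phenoxide of 8 (Cs2CO3, MeCN), a stronger and unencumbered nucleophile, displaces the sulfonate with inversion, and the route is rejoined at 13.

**Step 6.** The anionic phenoxide deactivates the hindered aldehyde toward the ylide, and the free, very electron-rich 2-vinylphenol 8 can oligomerise through quinone-methide-type cations on work-up or storage. Fallback: the order is changed so that no free vinylphenol is made. Starting from 7, Mitsunobu etherification with 12 gives the aldehyde ester F4 (methyl (R)-2-[3,4-bis(benzyloxy)phenyl]-2-aryloxyacetate with a formyl group in place of the vinyl group of 13). One treatment of F4 with excess Cp2Ti(μ-Cl)(μ-CH2)AlMe2 methylenates the aldehyde and the ester together, and the route is rejoined at 14.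

## Further compounds

F0 | step 11 | none | none
F1 | step 4 | 4β-(2,4,6-trihydroxyphenyl)-3-O-TBS-5,7,3′,4′-tetra-O-benzylepicatechin | CC(C)(C)[Si](C)(C)O[C@@H]1[C@@H](c2c(O)cc(O)cc2O)c2c(OCc3ccccc3)cc(OCc3ccccc3)cc2O[C@@H]1c1ccc(OCc2ccccc2)c(OCc2ccccc2)c1
F2 | step 4 | 4β-(3-formyl-2,4,6-trihydroxyphenyl)-3-O-TBS-5,7,3′,4′-tetra-O-benzylepicatechin | CC(C)(C)[Si](C)(C)O[C@@H]1[C@@H](c2c(O)cc(O)c(C=O)c2O)c2c(OCc3ccccc3)cc(OCc3ccccc3)cc2O[C@@H]1c1ccc(OCc2ccccc2)c(OCc2ccccc2)c1
F3 | step 9 | methyl (S)-2-[3,4-bis(benzyloxy)phenyl]-2-(methylsulfonyloxy)acetate | COC(=O)[C@@H](OS(C)(=O)=O)c1ccc(OCc2ccccc2)c(OCc2ccccc2)c1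
F4 | step 6 | methyl (R)-2-[3,4-bis(benzyloxy)phenyl]-2-aryloxyacetate with the ring D formyl group retained (aryl = ring D of 7, bonded through its phenolic oxygen) | CC(C)(C)[Si](C)(C)O[C@@H]1[C@@H](c2c(OCc4ccccc4)cc(OCc4ccccc4)c(C=O)c2O[C@H](c4ccc(OCc5ccccc5)c(OCc5ccccc5)c4)C(=O)OC)c2c(OCc3ccccc3)cc(OCc3ccccc3)cc2O[C@@H]1c1ccc(OCc2ccccc2)c(OCc2ccccc2)c1
A1 | alternative 1 | 5-benzyloxy-3-(triisopropylsilyloxy)-2-[(E)-1-(lower-unit-8-yl)-3-(3,4-dibenzyloxyphenyl)allyl]phenol, lower unit = 5,7,3′,4′-tetra-O-benzyl-3-O-TBS-epicatechin | Oc1cc(OCc2ccccc2)cc(O[Si](C(C)C)(C(C)C)C(C)C)c1[C@H](c2c(OCc4ccccc4)cc(OCc4ccccc4)c3c2O[C@H](c4ccc(OCc5ccccc5)c(OCc5ccccc5)c4)[C@H](O[Si](C)(C)C(C)(C)C)C3)/C=C/c1ccc(OCc2ccccc2)c(OCc2ccccc2)c1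
A2 | alternative 1 | triisopropylsilyl ynol ether of (E)-3-(lower-unit-8-yl)-5-(3,4-dibenzyloxyphenyl)pent-4-en-1-yne | CC(C)[Si](C(C)C)(C(C)C)OC#C[C@H](c2c(OCc4ccccc4)cc(OCc4ccccc4)c3c2O[C@H](c4ccc(OCc5ccccc5)c(OCc5ccccc5)c4)[C@H](O[Si](C)(C)C(C)(C)C)C3)/C=C/c1ccc(OCc2ccccc2)c(OCc2ccccc2)c1
A3 | alternative 1 | 3-(benzyloxy)cyclobut-2-en-1-one | O=C1CC(OCc2ccccc2)=C1
A4 | alternative 2 | perbenzylated 3-O-galloylprocyanidin B2 with free C3′ hydroxyl | O=C(O[C@@H]1[C@@H](c2c(OCc4ccccc4)cc(OCc4ccccc4)c3c2O[C@H](c4ccc(OCc5ccccc5)c(OCc5ccccc5)c4)[C@H](O)C3)c2c(OCc3ccccc3)cc(OCc3ccccc3)cc2O[C@@H]1c1ccc(OCc2ccccc2)c(OCc2ccccc2)c1)c1cc(OCc2ccccc2)c(OCc2ccccc2)c(OCc2ccccc2)c1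
A5 | alternative 2 | 3-O-[3,4,5-tris(benzyloxy)benzoyl]-5,7,3′,4′-tetra-O-benzylepicatechin carrying at C4β a 2,4-bis(benzyloxy)phenyl group whose 6-oxygen bears the (3,4-dibenzyloxyphenyl)(oxiran-2-yl)methyl group | O=C(O[C@@H]1[C@@H](c2c(OCc4ccccc4)cc(OCc4ccccc4)cc2O[C@H](c4ccc(OCc5ccccc5)c(OCc5ccccc5)c4)[C@H]4CO4)c2c(OCc3ccccc3)cc(OCc3ccccc3)cc2O[C@@H]1c1ccc(OCc2ccccc2)c(OCc2ccccc2)c1)c1cc(OCc2ccccc2)c(OCc2ccccc2)c(OCc2ccccc2)c1
A6 | alternative 3 | 4β-(lower-unit-8-yl)-3α-(benzyldimethylsilyl)-5,7,3′,4′-tetra-O-benzylflavan, 2,3-cis-3,4-trans | C[Si](C)(Cc1ccccc1)[C@@H]1[C@@H](c2c(OCc4ccccc4)cc(OCc4ccccc4)c3c2O[C@H](c4ccc(OCc5ccccc5)c(OCc5ccccc5)c4)[C@H](O[Si](C)(C)C(C)(C)C)C3)c2c(OCc3ccccc3)cc(OCc3ccccc3)cc2O[C@@H]1c1ccc(OCc2ccccc2)c(OCc2ccccc2)c1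
A7 | alternative 3 | 3,5-bis(benzyloxy)-2-[hydroxy(lower-unit-8-yl)methyl]phenol | Oc1cc(OCc2ccccc2)cc(OCc2ccccc2)c1C(O)c1c(OCc2ccccc2)cc(OCc2ccccc2)c2c1O[C@H](c1ccc(OCc3ccccc3)c(OCc3ccccc3)c1)[C@H](O[Si](C)(C)C(C)(C)C)C2
A8 | alternative 3 | 3,5-bis(benzyloxy)-6-[(lower-unit-8-yl)methylidene]cyclohexa-2,4-dien-1-one (ortho-quinone methide) | O=C1C=C(OCc2ccccc2)C=C(OCc2ccccc2)C1=Cc1c(OCc2ccccc2)cc(OCc2ccccc2)c2c1O[C@H](c1ccc(OCc3ccccc3)c(OCc3ccccc3)c1)[C@H](O[Si](C)(C)C(C)(C)C)C2
A9 | alternative 3 | benzyl[(Z)-2-(3,4-bis(benzyloxy)phenyl)ethenyl]dimethylsilane | C[Si](C)(Cc1ccccc1)/C=C\c1ccc(OCc2ccccc2)c(OCc2ccccc2)c1
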